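**Assumption:** the target is drawn as the free hydrogen sulfate, so the sulfate monoesters 14 and 15 are written in that form. In practice they would be handled as triethylammonium salts and 15 set free by proton exchange at the very end.

## The problem

Compound 15 is a flavonol. Benzo ring A is fused to pyranone ring C across C4a–C8a, the 4-hydroxyphenyl ring B sits on C2, and the enolic O3 carries a sulfate monoester. Ring A bears hydroxyls on C5, C6 and C7 besides O1 on C8a, so four of its six carbons carry oxygen and only C8 is a CH. There is no stereocentre, so nothing has to be set or relayed; every difficulty is regiochemical. Of five hydroxyls, exactly one must be sulfated, and it is O3, which is hindered and less acidic than the 7- and 4'-hydroxyls. Ring C must also close at C8a and not through the oxygen on the other side of C4a, which would give the wrong oxygenation pattern. The sulfate monoester hydrolyses in acid and does not survive the boron or aluminium halides used to cleave aryl methyl ethers, so it must come late and be followed only by neutral deprotection. The 5,6,7-trihydroxylated ring A is oxidised by air in base, and strong acid can open ring C and scramble the 5,6,7 and 5,7,8 patterns (Wessely–Moser rearrangement). The enabling feature is the catechol formed by the C6 and C7 hydroxyls: in its o-quinone, C8a is the β-carbon of the enone C7(=O)–C8=C8a. An oxygen nucleophile on the C4 side chain can therefore form O1–C8a from a C–H bond, and ring A can be bought with three oxygens instead of four.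

## Retrosynthesis

**Benzyl–oxygen bonds, 15 from 14.** The last step must leave the sulfate alone. The three O–CH2Ph bonds at O6, O7 and O4' are therefore cut last, by neutral hydrogenolysis of 14. Methyl ethers were rejected because their removal needs Lewis acids that destroy the sulfate. The forward step only has to spare the tetrasubstituted C2=C3 bond and keep the medium non-acidic.

**Sulfur–oxygen bond, 14 from 13.** In 13 only the 3- and 5-hydroxyls are free, and the 5-hydroxyl is locked in a hydrogen bond to the C4 carbonyl. O3 is thus the only position open to a mild O-sulfonation. Sulfating the unprotected pentahydroxyflavone would go to the more acidic 7- and 4'-hydroxyls first. This cut fixes the protecting-group logic: O3 needs a group of its own, removable while O6, O7 and O4' stay masked.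

**Protecting-group exchange, 13 from 12 from 11.** Diol 13 comes from 12 by acid cleavage of two methoxymethyl (MOM) acetals on O3 and O5, with benzyl ethers untouched. Compound 12 comes from triol 11 by benzylation of the 6-, 7- and 4'-hydroxyls. These two steps are the price of an unambiguous sulfation and use only acid-labile and hydrogenolysis-labile groups.

**O1–C8a, 11 from 9 via quinone 10.** This is the strategic cut. The usual flavonol disconnections (O1–C2 cyclodehydration of an o-hydroxyaryl diketone, or oxidative cyclisation of a chalcone) need ring A with four oxygens already in place and two competing ortho oxygens. Cutting O1–C8a back to a C–H bond gives the open diketone 9, whose ring A is a 3,4-dihydroxy-2-alkoxyphenyl ketone. The forward reaction must oxidise only the catechol and let the enol oxygen of the far carbonyl add to the quinone carbon ortho to the acyl group. The O5 MOM group blocks the alternative closure.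

**Ketal and benzyl ether, 9 from 8.** The catechol of 9 and its 4'-phenol are released from 8 by one hydrogenolysis, which cleaves a diphenylmethylene ketal and a benzyl ether and leaves both MOM acetals. Acid-labile catechol protection would not be orthogonal to MOM, so a hydrogenolysable ketal was chosen. The 4'-phenol of 9 is harder to oxidise than the catechol and is re-benzylated later with the catechol oxygens.

**C3–C4, 8 from 3 and 6 via enolate 7.** The bond between the ring A carbonyl carbon and the oxygenated central carbon is cut as a crossed Claisen condensation. Ester 3 has no α-hydrogens, and ketone 6 already carries the C3 oxygen as its MOM ether. The reverse polarity would need an α-oxygenated ring A ketone, which is much harder to obtain.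

**Fragments, 3 from 2 from 1, and 6 from 5 from 4.** Ester 3 comes from commercial methyl 2,3,4-trihydroxybenzoate 1. The ketal 2 forms across O3 and O4 because the 2-hydroxyl is chelated to the ester, and the remaining hydroxyl is then capped as MOM. Ketone 6 comes from commercial 2-hydroxy-1-(4-hydroxyphenyl)ethanone 4 by phenol benzylation (5) and MOM protection of the ketol.

## Roads not taken

**Alternative 1: intramolecular benzoin union of C3 and C4.** The cut is C3–C4 with ring C closed as a saturated ring. Dialdehyde A1 (an aryl aldehyde with an O–CH(aryl)–CHO arm in the ortho position) would be treated with a thiazolium-derived carbene and an amine base to give the 3-hydroxychroman-4-one A2.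

- Merits: it is catalytic, metal-free and installs the C3 oxygen directly. Carbene-catalysed intramolecular benzoin closures to chromanones are an established reaction class, so this road has firmer precedent than the anodic closure of 9.
- Weak points: the carbene must add to the hindered, electron-rich aromatic aldehyde and not to the more electrophilic aliphatic one, otherwise the isomeric 4-hydroxychroman-3-one results. A1 contains an α-aryl-α-aryloxy aldehyde that enolises and oxidises easily. A2 has two stereocentres the target does not need and must be dehydrogenated to the flavonol. Ring A of A1 needs all four oxygens before the key step.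
- Comparison: the chosen plan reaches the aromatic chromone in the ring-forming step, starts from a three-oxygen ring A and keeps O3 in a form that can be unmasked selectively. That is what it sets against the better precedent here.

**Alternative 2: one-carbon insertion into a benzofuranone.** The cuts are C2–C3 and C3–C4. The 3-silyloxybenzofuran A3 would take up a dibromocarbene generated in basic medium; the cyclopropane opens with loss of bromide and the silyl group to give the 3-bromoflavone A4.

- Merits: ring C is made in a single ring expansion, two skeletal bonds form at once, and the bromide of A4 is a flexible handle. In bonds formed per step it is better than the chosen plan.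
- Weak points: C3 arrives as C–Br and must be turned into C–O on a vinylogous ester that also accepts nucleophiles at C2, adding steps exactly where the sulfate has to go. The parent ketone of A3 autoxidises readily at C2 and must be silylated on oxygen. Ring A again needs four oxygens.
- Comparison: the chosen plan carries the C3 oxygen from the start, already differentiated as a MOM ether, and that outweighs the shorter ring construction.

**Alternative 3: ring A by cyclobutenone opening and six-electron electrocyclisation.** The cut is C4a–C5, with ring A built last. Heating the pyranonyl cyclobutenone A5 would open the four-membered ring to a dienylketene, which closes onto the free pyranone carbon and tautomerises to the 5-hydroxyflavone A6.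

- Merits: the substitution pattern of ring A is fixed by construction, the step needs no reagent, and the 5-hydroxyl of A6 emerges already differentiated from O6 and O7. The chosen plan has to arrange that with a protecting group. The pericyclic cascade is well precedented for aryl and vinyl cyclobutenones.
- Weak points: A5 is costly to make. It needs a 2-aryl-3-alkoxy-4-pyranone, attachment of a squarate-derived ring and adjustment of the ring carbon to the deoxy level (otherwise an extra oxygen appears at C8). That front end alone is longer than the entire route to 9. The oxygens on C6 and C7 come from the squarate as ethers and would need a hydrogenolysable variant to fit the sulfation endgame.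
- Comparison: this is the most elegant answer to ring A regiochemistry, but the chosen plan buys rings A and B and spends its one uncertain step on a single C–O bond.

All three alternatives, as drawn with methyl ethers, would face the same O3 differentiation problem. The comparison therefore rests on the key steps and the length of the precursors.

Key step: step 7

## Route

Step 1
Reactants: 1 methyl 2,3,4-trihydroxybenzoate
Product: 2 methyl 4-hydroxy-2,2-diphenyl-1,3-benzodioxole-5-carboxylate
Conditions: Ph2CCl2 (1.3 equiv), Ph2O, 175 °C
Reagents that add atoms: dichlorodiphenylmethane, ClC(Cl)(c1ccccc1)c1ccccc1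
Why: Ketalisation of a catechol by double substitution on a gem-dichloride; the 2-hydroxyl is hydrogen-bonded to the ester carbonyl and is the least nucleophilic, so the five-membered ketal should form across O3 and O4, as is usual for chelated 2,3,4-trihydroxyaryl carbonyl compounds.

Step 2
Reactants: 2 methyl 4-hydroxy-2,2-diphenyl-1,3-benzodioxole-5-carboxylate
Product: 3 methyl 4-(methoxymethoxy)-2,2-diphenyl-1,3-benzodioxole-5-carboxylate
Conditions: NaH, MOMCl, DMF, 0 °C → rt
Reagents that add atoms: chloromethyl methyl ether, COCCl
Why: Williamson-type O-alkylation; NaH breaks the chelate and the sodium phenoxide is alkylated by the reactive chloromethyl ether, while the ester and ketal are inert.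

Step 3
Reactants: 4 2-hydroxy-1-(4-hydroxyphenyl)ethan-1-one
Product: 5 1-[4-(benzyloxy)phenyl]-2-hydroxyethan-1-one
Conditions: BnBr (1.05 equiv), K2CO3, acetone, reflux
Reagents that add atoms: benzyl bromide, BrCc1ccccc1
Why: Chemoselective Williamson etherification; K2CO3 ionises the acylphenol but not the much less acidic primary ketol hydroxyl, so only the phenol oxygen should be benzylated.

Step 4
Reactants: 5 1-[4-(benzyloxy)phenyl]-2-hydroxyethan-1-one
Product: 6 1-[4-(benzyloxy)phenyl]-2-(methoxymethoxy)ethan-1-one
Conditions: MOMCl, iPr2NEt, CH2Cl2, 0 °C → rt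
Reagents that add atoms: chloromethyl methyl ether, COCCl
Why: Alkoxymethylation of a primary alcohol under amine base, the standard way to protect a ketol without forming an enolate.

Step 5
Reactants: 3 methyl 4-(methoxymethoxy)-2,2-diphenyl-1,3-benzodioxole-5-carboxylate; 6 1-[4-(benzyloxy)phenyl]-2-(methoxymethoxy)ethan-1-one
Product: 8 1-[4-(benzyloxy)phenyl]-2-(methoxymethoxy)-3-[4-(methoxymethoxy)-2,2-diphenyl-1,3-benzodioxol-5-yl]propane-1,3-dione, via lithium (Z)-enolate 7 (not isolated)
Conditions: 6, LiN(SiMe3)2 (2.5 equiv), THF, −78 °C; then 3, −78 °C → rt; aq. NH4Cl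
Reagents that add atoms: none
Why: Crossed Claisen condensation; the preformed ketone enolate is C-acylated by an ester without α-hydrogens, and deprotonation of the product diketone by the excess base drives the equilibrium. The central carbon of 8 is a labile, racemic stereocentre that is lost in step 7.

Step 6
Reactants: 8 1-[4-(benzyloxy)phenyl]-2-(methoxymethoxy)-3-[4-(methoxymethoxy)-2,2-diphenyl-1,3-benzodioxol-5-yl]propane-1,3-dione
Product: 9 1-[3,4-dihydroxy-2-(methoxymethoxy)phenyl]-3-(4-hydroxyphenyl)-2-(methoxymethoxy)propane-1,3-dione
Conditions: H2 (1 atm), Pd(OH)2/C, THF/MeOH, rt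
Reagents that add atoms: none
Why: Catalytic hydrogenolysis of benzylic C–O bonds cleaves the doubly benzylic ketal and the benzyl ether together; MOM acetals and the aryl ketones should survive neutral conditions at atmospheric pressure, and 9 is kept under inert gas.

Step 7
Reactants: 9 1-[3,4-dihydroxy-2-(methoxymethoxy)phenyl]-3-(4-hydroxyphenyl)-2-(methoxymethoxy)propane-1,3-dione
Product: 11 6,7-dihydroxy-2-(4-hydroxyphenyl)-3,5-bis(methoxymethoxy)-4H-chromen-4-one, via o-quinone 10 (not isolated)
Conditions: graphite anode, stainless-steel cathode, undivided cell, constant current, ca. 2 F/mol; MeCN/0.2 M aq. NaH2PO4–Na2HPO4 (pH 7) 1:1, 5 mM, rt, N2; aq. Na2S2O4 wash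
Reagents that add atoms: none
Why: Proposed new method: two-electron, two-proton oxidation of the catechol at graphite should give o-quinone 10, in which the ring CH ortho to the acyl group (the future C8a) is the β-carbon of the enone C7(=O)–C8=C8a; the enol or enolate oxygen of the 4-hydroxybenzoyl carbonyl adds there, and loss of the C8a proton re-aromatises ring A to the 6,7-dihydroxychromone 11. The closest known reaction type is anodic oxidation of catechols to o-quinones trapped in situ by 1,3-dicarbonyl nucleophiles, and the site of attack matches the intramolecular amine addition of dopaquinone; new here are the tethered enol oxygen as nucleophile and a chromone as product. Ring C closes in a 6-exo-trig mode, since the attacked C8=C8a bond lies outside the new ring. No stereocentre is formed and the labile one of 9 disappears. The catechol is expected to be oxidised at a clearly lower potential than the 4-acylphenol and the MOM ethers, which secures chemoselectivity. Regioselectivity rests on the tether: attack by the diketone carbon or the other carbonyl oxygen would need a four-membered ring, addition at the acyl-bearing carbon gives only a reversible spiro adduct that cannot aromatise, O5 is capped as its MOM ether, and high dilution disfavours addition of water or a second molecule. Product 11 is a more electron-rich catechol than 9, so the charge is limited to about 2 F/mol and any product quinone is returned by the dithionite wash.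

Step 8
Reactants: 11 6,7-dihydroxy-2-(4-hydroxyphenyl)-3,5-bis(methoxymethoxy)-4H-chromen-4-one
Product: 12 6,7-bis(benzyloxy)-2-[4-(benzyloxy)phenyl]-3,5-bis(methoxymethoxy)-4H-chromen-4-one
Conditions: BnBr (3.5 equiv), K2CO3, DMF, rt → 50 °C, Ar
Reagents that add atoms: benzyl bromide, BrCc1ccccc1
Why: Williamson etherification of the three phenols; the MOM acetals are base-stable and exclusion of air protects the catechol until it is capped.

Step 9
Reactants: 12 6,7-bis(benzyloxy)-2-[4-(benzyloxy)phenyl]-3,5-bis(methoxymethoxy)-4H-chromen-4-one
Product: 13 6,7-bis(benzyloxy)-2-[4-(benzyloxy)phenyl]-3,5-dihydroxy-4H-chromen-4-one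
Conditions: 3 M aq. HCl, MeOH/THF, 50 °C
Reagents that add atoms: none
Why: Acid-catalysed acetal cleavage removes both MOM groups; benzyl ethers are inert to dilute HCl, and the acid is too mild to open ring C.

Step 10
Reactants: 13 6,7-bis(benzyloxy)-2-[4-(benzyloxy)phenyl]-3,5-dihydroxy-4H-chromen-4-one
Product: 14 6,7-bis(benzyloxy)-2-[4-(benzyloxy)phenyl]-5-hydroxy-4-oxo-4H-chromen-3-yl hydrogen sulfate
Conditions: SO3·NMe3 (excess), Et3N, DMF, 55 °C
Reagents that add atoms: sulfur trioxide–trimethylamine complex, C[N+](C)(C)S(=O)(=O)[O-]
Why: O-sulfonation of a hydroxyl by an amine–SO3 complex; the 5-hydroxyl is held in a six-membered hydrogen bond to C4=O and should not react, all other oxygens are benzylated, so only O3 is sulfated.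

Step 11
Reactants: 14 6,7-bis(benzyloxy)-2-[4-(benzyloxy)phenyl]-5-hydroxy-4-oxo-4H-chromen-3-yl hydrogen sulfate
Product: 15 5,6,7-trihydroxy-2-(4-hydroxyphenyl)-4-oxo-4H-chromen-3-yl hydrogen sulfate
Conditions: H2 (1 atm), 10% Pd/C, Et3N (1 equiv), MeOH/THF, rt; then sulfonic acid resin (H+ form), 0 °C, freeze-drying
Reagents that add atoms: none
Why: Hydrogenolysis of three benzyl ethers; the sulfate monoester anion is inert to H2 over palladium, the amine keeps the medium non-acidic so the ester is not solvolysed, and the tetrasubstituted C2=C3 bond of the vinylogous ester should not be reduced at atmospheric pressure.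

## Compound list

1 | methyl 2,3,4-trihydroxybenzoate | COC(=O)c1ccc(O)c(O)c1O | starting material
2 | methyl 4-hydroxy-2,2-diphenyl-1,3-benzodioxole-5-carboxylate | COC(=O)c1ccc2OC(c3ccccc3)(c3ccccc3)Oc2c1O | intermediate
3 | methyl 4-(methoxymethoxy)-2,2-diphenyl-1,3-benzodioxole-5-carboxylate | COCOc1c(C(=O)OC)ccc2OC(c3ccccc3)(c3ccccc3)Oc12 | intermediate
4 | 2-hydroxy-1-(4-hydroxyphenyl)ethan-1-one | O=C(CO)c1ccc(O)cc1 | starting material
5 | 1-[4-(benzyloxy)phenyl]-2-hydroxyethan-1-one | O=C(CO)c1ccc(OCc2ccccc2)cc1 | intermediate
6 | 1-[4-(benzyloxy)phenyl]-2-(methoxymethoxy)ethan-1-one | COCOCC(=O)c1ccc(OCc2ccccc2)cc1 | intermediate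
7 | lithium (Z)-1-[4-(benzyloxy)phenyl]-2-(methoxymethoxy)ethen-1-olate | [Li+].[O-]/C(=C\OCOC)c1ccc(OCc2ccccc2)cc1 | intermediate (not isolated)
8 | 1-[4-(benzyloxy)phenyl]-2-(methoxymethoxy)-3-[4-(methoxymethoxy)-2,2-diphenyl-1,3-benzodioxol-5-yl]propane-1,3-dione (racemic, enolisable) | COCOC(C(=O)c1ccc(OCc2ccccc2)cc1)C(=O)c1ccc2OC(c3ccccc3)(c3ccccc3)Oc2c1OCOC | intermediate
9 | 1-[3,4-dihydroxy-2-(methoxymethoxy)phenyl]-3-(4-hydroxyphenyl)-2-(methoxymethoxy)propane-1,3-dione (racemic, enolisable) | COCOC(C(=O)c1ccc(O)cc1)C(=O)c1ccc(O)c(O)c1OCOC | intermediate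
10 | 1-(4-hydroxyphenyl)-2-(methoxymethoxy)-3-[2-(methoxymethoxy)-3,4-dioxocyclohexa-1,5-dien-1-yl]propane-1,3-dione | COCOC(C(=O)c1ccc(O)cc1)C(=O)C1=C(OCOC)C(=O)C(=O)C=C1 | intermediate (not isolated)
11 | 6,7-dihydroxy-2-(4-hydroxyphenyl)-3,5-bis(methoxymethoxy)-4H-chromen-4-one | COCOc1c(-c2ccc(O)cc2)oc2cc(O)c(O)c(OCOC)c2c1=O | intermediate
12 | 6,7-bis(benzyloxy)-2-[4-(benzyloxy)phenyl]-3,5-bis(methoxymethoxy)-4H-chromen-4-one | COCOc1c(-c2ccc(OCc3ccccc3)cc2)oc2cc(OCc3ccccc3)c(OCc3ccccc3)c(OCOC)c2c1=O | intermediate
13 | 6,7-bis(benzyloxy)-2-[4-(benzyloxy)phenyl]-3,5-dihydroxy-4H-chromen-4-one | O=c1c(O)c(-c2ccc(OCc3ccccc3)cc2)oc2cc(OCc3ccccc3)c(OCc3ccccc3)c(O)c12 | intermediate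
14 | 6,7-bis(benzyloxy)-2-[4-(benzyloxy)phenyl]-5-hydroxy-4-oxo-4H-chromen-3-yl hydrogen sulfate | O=c1c(OS(=O)(=O)O)c(-c2ccc(OCc3ccccc3)cc2)oc2cc(OCc3ccccc3)c(OCc3ccccc3)c(O)c12 | intermediate
15 | 5,6,7-trihydroxy-2-(4-hydroxyphenyl)-4-oxo-4H-chromen-3-yl hydrogen sulfate | O=c1c(OS(=O)(=O)O)c(-c2ccc(O)cc2)oc2cc(O)c(O)c(O)c12 | target

## Step count and least certain steps

Total step count: 11. Longest linear sequence: 9 steps (1 → 2 → 3 → 8 → 9 → 11 → 12 → 13 → 14 → 15; the branch from 4 through 5 and 6 is equally long).

**Step 7 (key step, proposed new method).** The most likely failure is intermolecular consumption of quinone 10 before the enol oxygen closes: addition of water or of a second catechol molecule, leading to oligomers. The 2-alkoxy-1,3-diketone is only partly enolised at pH 7, and the acyl group is twisted by two ortho substituents. The second hazard is further oxidation of the product catechol, which is more electron-rich than 9.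

Fallback, by known chemistry, leaving the route at 3 and returning at 11: the O1–C8a bond is made by copper-catalysed intramolecular O-arylation instead of oxidation. Ester 3 is saponified (LiOH, aqueous THF/MeOH) to 4-(methoxymethoxy)-2,2-diphenyl-1,3-benzodioxole-5-carboxylic acid F1. Carboxylate-directed ortho-lithiation (s-BuLi/TMEDA, THF, −78 °C) and quenching with I2 should give 6-iodo-4-(methoxymethoxy)-2,2-diphenyl-1,3-benzodioxole-5-carboxylic acid F2, the only free ortho position being the future C8a. Activation with 1,1'-carbonyldiimidazole gives 1H-imidazol-1-yl[6-iodo-4-(methoxymethoxy)-2,2-diphenyl-1,3-benzodioxol-5-yl]methanone F3, which is not isolated but added to enolate 7. This gives 1-[4-(benzyloxy)phenyl]-3-[6-iodo-4-(methoxymethoxy)-2,2-diphenyl-1,3-benzodioxol-5-yl]-2-(methoxymethoxy)propane-1,3-dione F4. CuI with 1,10-phenanthroline and K2CO3 in DMF then closes ring C by displacement of iodide by the enolate oxygen, giving 2-[4-(benzyloxy)phenyl]-3,5-bis(methoxymethoxy)-6,7-[(diphenylmethylene)bis(oxy)]-4H-chromen-4-one F5. Hydrogenolysis over Pd(OH)2/C as in step 6 removes the ketal and the benzyl ether and delivers 11.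

**Step 5 (Claisen condensation).** The likely failure is incomplete acylation with competing self-aldol of the ketone. Ester 3 is electron-rich and ortho-substituted, so it is a slow acyl acceptor, and proton exchange between enolate 7 and free ketone 6 becomes competitive on warming.

Fallback, leaving at 3 and returning at 8: aldol addition followed by oxidation. Ester 3 is reduced with LiAlH4 to [4-(methoxymethoxy)-2,2-diphenyl-1,3-benzodioxol-5-yl]methanol F6 and oxidised with MnO2 to 4-(methoxymethoxy)-2,2-diphenyl-1,3-benzodioxole-5-carbaldehyde F7. Enolate 7 adds to the aldehyde at −78 °C to give 1-[4-(benzyloxy)phenyl]-3-hydroxy-2-(methoxymethoxy)-3-[4-(methoxymethoxy)-2,2-diphenyl-1,3-benzodioxol-5-yl]propan-1-one F8 as a mixture of diastereomers. Dess–Martin periodinane converts both diastereomers into 8.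

**Step 10 (sulfation).** The likely failure is sluggish or misdirected sulfonation. The enolic 3-hydroxyl is flanked by the aryl group and the carbonyl, so forcing conditions may begin to sulfonate the 5-hydroxyl, and the ionic product is hard to purify.

Fallback, leaving at 13 and returning at 14: a protected sulfate diester. 2,2,2-Trichloroethyl chlorosulfate with Et3N and 4-(dimethylamino)pyridine should give the neutral, chromatographable 6,7-bis(benzyloxy)-2-[4-(benzyloxy)phenyl]-5-hydroxy-4-oxo-4H-chromen-3-yl 2,2,2-trichloroethyl sulfate F9. Zn and HCO2NH4 in MeOH then remove the trichloroethyl group reductively to give 14.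

**Step 11 (final hydrogenolysis).** The likely failure is loss of the sulfate by acid-catalysed solvolysis as free phenols accumulate, stalling of the debenzylation on the ionic substrate, or air oxidation of the trihydroxylated ring A during work-up.

Fallback, leaving at 11 and returning at 15: acyl protection and a basic final deprotection. Triol 11 is acetylated (Ac2O, pyridine) to 2-[4-(acetyloxy)phenyl]-3,5-bis(methoxymethoxy)-4-oxo-4H-chromene-6,7-diyl diacetate F10. Anhydrous CF3CO2H in CH2Cl2 cleaves the two MOM groups without touching the aryl acetates and gives 2-[4-(acetyloxy)phenyl]-3,5-dihydroxy-4-oxo-4H-chromene-6,7-diyl diacetate F11. SO3·pyridine in pyridine sulfates O3 to give 2-[4-(acetyloxy)phenyl]-5-hydroxy-4-oxo-3-(sulfooxy)-4H-chromene-6,7-diyl diacetate F12. Methanolysis with K2CO3 in MeOH at 0 °C under argon, followed by proton exchange on a sulfonic acid resin, gives 15.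

## Further compounds

F1 | step 7 | 4-(methoxymethoxy)-2,2-diphenyl-1,3-benzodioxole-5-carboxylic acid | COCOc1c(C(=O)O)ccc2OC(c3ccccc3)(c3ccccc3)Oc12
F2 | step 7 | 6-iodo-4-(methoxymethoxy)-2,2-diphenyl-1,3-benzodioxole-5-carboxylic acid | COCOc1c(C(=O)O)c(I)cc2OC(c3ccccc3)(c3ccccc3)Oc12
F3 | step 7 | 1H-imidazol-1-yl[6-iodo-4-(methoxymethoxy)-2,2-diphenyl-1,3-benzodioxol-5-yl]methanone | COCOc1c(C(=O)n2ccnc2)c(I)cc2OC(c3ccccc3)(c3ccccc3)Oc12
F4 | step 7 | 1-[4-(benzyloxy)phenyl]-3-[6-iodo-4-(methoxymethoxy)-2,2-diphenyl-1,3-benzodioxol-5-yl]-2-(methoxymethoxy)propane-1,3-dione (racemic) | COCOC(C(=O)c1ccc(OCc2ccccc2)cc1)C(=O)c1c(I)cc2OC(c3ccccc3)(c3ccccc3)Oc2c1OCOC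
F5 | step 7 | 2-[4-(benzyloxy)phenyl]-3,5-bis(methoxymethoxy)-6,7-[(diphenylmethylene)bis(oxy)]-4H-chromen-4-one | COCOc1c(-c2ccc(OCc3ccccc3)cc2)oc2cc3OC(c4ccccc4)(c4ccccc4)Oc3c(OCOC)c2c1=O
F6 | step 5 | [4-(methoxymethoxy)-2,2-diphenyl-1,3-benzodioxol-5-yl]methanol | COCOc1c(CO)ccc2OC(c3ccccc3)(c3ccccc3)Oc12
F7 | step 5 | 4-(methoxymethoxy)-2,2-diphenyl-1,3-benzodioxole-5-carbaldehyde | COCOc1c(C=O)ccc2OC(c3ccccc3)(c3ccccc3)Oc12
F8 | step 5 | 1-[4-(benzyloxy)phenyl]-3-hydroxy-2-(methoxymethoxy)-3-[4-(methoxymethoxy)-2,2-diphenyl-1,3-benzodioxol-5-yl]propan-1-one (mixture of diastereomers) | COCOC(C(=O)c1ccc(OCc2ccccc2)cc1)C(O)c1ccc2OC(c3ccccc3)(c3ccccc3)Oc2c1OCOC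
F9 | step 10 | 6,7-bis(benzyloxy)-2-[4-(benzyloxy)phenyl]-5-hydroxy-4-oxo-4H-chromen-3-yl 2,2,2-trichloroethyl sulfate | O=c1c(OS(=O)(=O)OCC(Cl)(Cl)Cl)c(-c2ccc(OCc3ccccc3)cc2)oc2cc(OCc3ccccc3)c(OCc3ccccc3)c(O)c12
F10 | step 11 | 2-[4-(acetyloxy)phenyl]-3,5-bis(methoxymethoxy)-4-oxo-4H-chromene-6,7-diyl diacetate | COCOc1c(-c2ccc(OC(C)=O)cc2)oc2cc(OC(C)=O)c(OC(C)=O)c(OCOC)c2c1=O
F11 | step 11 | 2-[4-(acetyloxy)phenyl]-3,5-dihydroxy-4-oxo-4H-chromene-6,7-diyl diacetate | O=c1c(O)c(-c2ccc(OC(C)=O)cc2)oc2cc(OC(C)=O)c(OC(C)=O)c(O)c12
F12 | step 11 | 2-[4-(acetyloxy)phenyl]-5-hydroxy-4-oxo-3-(sulfooxy)-4H-chromene-6,7-diyl diacetate | O=c1c(OS(=O)(=O)O)c(-c2ccc(OC(C)=O)cc2)oc2cc(OC(C)=O)c(OC(C)=O)c(O)c12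
A1 | alternative 1 | 2,3,4-trimethoxy-6-[1-(4-methoxyphenyl)-2-oxoethoxy]benzaldehyde (racemic) | COc1ccc(cc1)C(C=O)Oc1cc(OC)c(OC)c(OC)c1C=O
A2 | alternative 1 | 3-hydroxy-5,6,7-trimethoxy-2-(4-methoxyphenyl)chroman-4-one (mixture of stereoisomers) | COc1ccc(cc1)C1Oc2cc(OC)c(OC)c(OC)c2C(=O)C1O
A3 | alternative 2 | tert-butyl(dimethyl){[4,5,6-trimethoxy-2-(4-methoxyphenyl)-1-benzofuran-3-yl]oxy}silane | COc1ccc(cc1)-c1oc2cc(OC)c(OC)c(OC)c2c1O[Si](C)(C)C(C)(C)C
A4 | alternative 2 | 3-bromo-5,6,7-trimethoxy-2-(4-methoxyphenyl)-4H-chromen-4-one | COc1ccc(cc1)-c1oc2cc(OC)c(OC)c(OC)c2c(=O)c1Br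
A5 | alternative 3 | 2,3-dimethoxy-4-[5-methoxy-6-(4-methoxyphenyl)-4-oxo-4H-pyran-2-yl]cyclobut-2-en-1-one (racemic) | COc1ccc(cc1)-c1oc(cc(=O)c1OC)C1C(=O)C(OC)=C1OC
A6 | alternative 3 | 5-hydroxy-3,6,7-trimethoxy-2-(4-methoxyphenyl)-4H-chromen-4-one | COc1ccc(cc1)-c1oc2cc(OC)c(OC)c(O)c2c(=O)c1OC
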